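**Retrosynthetic overview**

1. Colupulone ⇐ its ring ethyl enol ether (hydrolysis) ⇐ a one-flask union of three components: diethyl prenylmalonate, 2,2-diprenylacetyl chloride and 1-ethoxy-4-methylpent-1-yn-3-one.
2. Ring bonds cut, in the order in which they are made: (a) monoprenyl carbon to the ring carbonyl carbon beside the gem-diprenyl carbon (malonate C-acylation); (b) gem-diprenyl carbon to the oxygenated ring carbon between it and the isobutyryl-bearing carbon (conjugate addition to the alkoxy-ynone); (c) isobutyryl-bearing carbon to the oxygenated ring carbon between it and the monoprenyl carbon (Claisen closure on a malonate ester).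
3. Enabling feature: the only ring is a cyclohexane-1,3,5-trione (drawn as a dienol) in which three carbonyl-level acceptor carbons alternate with three donor carbons (gem-diprenyl carbon, monoprenyl carbon, isobutyryl-bearing carbon). It is therefore a head-to-tail cyclotrimer of three two-carbon units, each with one donor and one acceptor carbon; a second ester on the monoprenyl carbon serves as a temporary activating and blocking group and is expelled in the same flask.
4. Both prenylated components come from diethyl malonate and prenyl bromide (the monoalkylated ester is used as such and is also dialkylated and taken to the acid chloride); the ynone comes from ethoxyacetylene and N-methoxy-N-methylisobutyramide.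
5. Ring order: one ring only, the six-membered carbocycle, closed in the key step.

Key step: step 6

Assumption: colupulone is an achiral cyclic β-triketone and is treated as one compound whichever enol tautomer is drawn; the route sets no stereocentre.

**Step 1**
Reactants: 1 diethyl malonate; 2 1-bromo-3-methylbut-2-ene (prenyl bromide)
Product: 3 diethyl 2-(3-methylbut-2-en-1-yl)propanedioate
Conditions: NaH (1.0 equiv), 1 (2.0 equiv), THF, 0 °C; 2 (1.0 equiv), 0 → 23 °C
Reagents that add atoms: none
Why: Malonic ester alkylation: the sodium malonate displaces bromide from the primary allylic bromide (SN2), and the excess of 1 should keep dialkylation low.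

**Step 2**
Reactants: 3 diethyl 2-(3-methylbut-2-en-1-yl)propanedioate; 2 1-bromo-3-methylbut-2-ene
Product: 4 diethyl 2,2-bis(3-methylbut-2-en-1-yl)propanedioate
Conditions: NaH (1.1 equiv), THF/DMF, 0 °C; 2 (1.1 equiv), 0 → 23 °C
Reagents that add atoms: none
Why: Second malonic ester alkylation (SN2) of the tertiary malonate anion with the unhindered allylic bromide, a standard way to geminally diallylated malonates.

**Step 3**
Reactants: 4 diethyl 2,2-bis(3-methylbut-2-en-1-yl)propanedioate
Product: 6 5-methyl-2-(3-methylbut-2-en-1-yl)hex-4-enoic acid, via 2,2-bis(3-methylbut-2-en-1-yl)propanedioic acid 5 (not isolated)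
Conditions: KOH (4 equiv), EtOH/H2O, reflux; 1 M HCl, 0 °C; Cu2O (5 mol %), MeCN, 80 °C
Reagents that add atoms: potassium hydroxide, [K+].[OH-]
Why: Ester saponification followed by decarboxylation of the geminal diacid (malonic acid synthesis); the Cu2O-promoted variant runs near neutrality at moderate temperature, so the trisubstituted alkenes should not be captured by the carboxyl groups.

**Step 4**
Reactants: 6 5-methyl-2-(3-methylbut-2-en-1-yl)hex-4-enoic acid
Product: 7 5-methyl-2-(3-methylbut-2-en-1-yl)hex-4-enoyl chloride
Conditions: (COCl)2 (1.2 equiv), DMF (cat.), CH2Cl2, 0 → 23 °C; volatiles removed at once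
Reagents that add atoms: oxalyl chloride, O=C(Cl)C(=O)Cl
Why: Acid chloride formation through the catalytic chloroiminium (Vilsmeier-type) activator; low temperature and prompt evaporation should keep HCl from adding to the prenyl alkenes.

**Step 5**
Reactants: 8 ethoxyacetylene; 9 N-methoxy-N-methyl-2-methylpropanamide
Product: 12 1-ethoxy-4-methylpent-1-yn-3-one, via lithium ethoxyacetylide 10 (not isolated), via chelated lithium hemiaminal adduct 11 (not isolated)
Conditions: 8 (1.2 equiv), n-BuLi (1.1 equiv), THF, −78 °C; 9 (1.0 equiv), −78 → −20 °C; inverse quench into 0.5 M HCl/Et2O, 0 °C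
Reagents that add atoms: none
Why: Weinreb ketone synthesis: the acetylide adds only once because chelated adduct 11 survives until the cold acidic inverse quench, which also protonates the released hydroxylamine before it can add to the ynone.

**Step 6**
Reactants: 3 diethyl 2-(3-methylbut-2-en-1-yl)propanedioate; 7 5-methyl-2-(3-methylbut-2-en-1-yl)hex-4-enoyl chloride; 12 1-ethoxy-4-methylpent-1-yn-3-one
Product: 17 3-ethoxy-5-hydroxy-4,4,6-tris(3-methylbut-2-en-1-yl)-2-(2-methylpropanoyl)cyclohexa-2,5-dien-1-one (colupulone ethyl enol ether), via acylmalonate 13 (not isolated), via its sodium enolate 14 (not isolated), via sodium allenolate 15 (not isolated), via ring keto ester 16 (not isolated)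
Conditions: 3, NaH (1.0 equiv), THF, 0 °C; 7 (0.98 equiv), 0 → 23 °C; NaN(SiMe3)2 (1.0 equiv), −78 °C; 12 (1.05 equiv), −78 → 23 °C; AcOH (1.1 equiv)
Reagents that add atoms: none
Why: Proposed new method: a one-flask relay in which each C–C bond formation creates the nucleophile for the next: the sodium enolate of 3 is C-acylated by 7 to give 13, NaN(SiMe3)2 removes its only enolisable hydrogen (the methine between the ketone and the two prenyl arms) to give tetrasubstituted enolate 14, which adds through carbon to the ethoxy-bearing sp carbon of 12 (conjugate addition to an alkynylogous ester) and so creates the gem-diprenyl quaternary carbon. The resulting allenolate 15, which has no acidic hydrogen nearby, attacks one of the two geminal ester carbonyls, and the ethoxide expelled then removes the remaining ethoxycarbonyl group from 16 as diethyl carbonate (retro-Claisen), leaving the stabilised enolate of 17. The closest known reaction types are the Michael–Claisen (Michael–Dieckmann) anionic [4+2] annulation of ester-bearing carbanions with acetylenic acceptors and the base-mediated Claisen cyclisation of 3,5,7-triketo esters to acylphloroglucinols. The six-membered ring closes by a 6-exo-trig acyl substitution (Dieckmann-type Claisen condensation) of the allenolate carbon on an ester carbonyl; closure on the ketone is excluded because it would give a four-membered ring. No stereocentre has to be controlled: the ester-bearing carbon of 16 is formed racemic and becomes trigonal when the ester leaves, and the quaternary carbon carries two identical prenyl groups. The step needs C- rather than O-attack of the hindered enolate and attack at the ynone terminus rather than at its carbonyl, which the unhindered linear sp electrophile, the reversibility of aldol-type and O-vinylation adducts and the irreversible ring closure should secure, while the second ester on the malonate carbon fixes the site of enolisation, keeps the allenolate from being protonated and keeps the acceptor ester electrophilic.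

**Step 7**
Reactants: 17 colupulone ethyl enol ether
Product: 18 colupulone
Conditions: 1 M HCl, THF, 23 °C, argon
Reagents that add atoms: water, O
Why: Acid-catalysed addition–elimination hydrolysis of a vinylogous ester (an enol ether flanked by two acyl groups), which should be fast under conditions too mild to cyclise the prenyl groups onto the enols.

**Compound list**

1 | diethyl malonate | CCOC(=O)CC(=O)OCC | starting material
2 | 1-bromo-3-methylbut-2-ene (prenyl bromide) | CC(C)=CCBr | starting material
3 | diethyl 2-(3-methylbut-2-en-1-yl)propanedioate | CCOC(=O)C(CC=C(C)C)C(=O)OCC | intermediate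
4 | diethyl 2,2-bis(3-methylbut-2-en-1-yl)propanedioate | CCOC(=O)C(CC=C(C)C)(CC=C(C)C)C(=O)OCC | intermediate
5 | 2,2-bis(3-methylbut-2-en-1-yl)propanedioic acid | OC(=O)C(CC=C(C)C)(CC=C(C)C)C(=O)O | intermediate
6 | 5-methyl-2-(3-methylbut-2-en-1-yl)hex-4-enoic acid | OC(=O)C(CC=C(C)C)CC=C(C)C | intermediate
7 | 5-methyl-2-(3-methylbut-2-en-1-yl)hex-4-enoyl chloride | ClC(=O)C(CC=C(C)C)CC=C(C)C | intermediate
8 | ethoxyacetylene | CCOC#C | starting material
9 | N-methoxy-N-methyl-2-methylpropanamide | CC(C)C(=O)N(C)OC | starting material
10 | lithium ethoxyacetylide | [Li]C#COCC | intermediate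
11 | chelated lithium hemiaminal adduct of 10 and 9 | CCOC#CC(O[Li])(C(C)C)N(C)OC | intermediate
12 | 1-ethoxy-4-methylpent-1-yn-3-one | CCOC#CC(=O)C(C)C | intermediate
13 | diethyl 2-(3-methylbut-2-en-1-yl)-2-[5-methyl-2-(3-methylbut-2-en-1-yl)hex-4-enoyl]propanedioate (acylmalonate) | CCOC(=O)C(CC=C(C)C)(C(=O)OCC)C(=O)C(CC=C(C)C)CC=C(C)C | intermediate
14 | sodium enolate of 13 (enolate carbon is the one bearing two prenyl groups) | CCOC(=O)C(CC=C(C)C)(C(=O)OCC)C([O-])=C(CC=C(C)C)CC=C(C)C.[Na+] | intermediate
15 | sodium allenolate, conjugate adduct of 14 to 12 (allene axis not defined) | CCOC(=O)C(CC=C(C)C)(C(=O)OCC)C(=O)C(CC=C(C)C)(CC=C(C)C)C(OCC)=C=C([O-])C(C)C.[Na+] | intermediate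
16 | ethyl 4-ethoxy-1,5,5-tris(3-methylbut-2-en-1-yl)-3-(2-methylpropanoyl)-2,6-dioxocyclohex-3-ene-1-carboxylate (racemic) | CCOC1=C(C(=O)C(C)C)C(=O)C(CC=C(C)C)(C(=O)OCC)C(=O)C1(CC=C(C)C)CC=C(C)C | intermediate
17 | 3-ethoxy-5-hydroxy-4,4,6-tris(3-methylbut-2-en-1-yl)-2-(2-methylpropanoyl)cyclohexa-2,5-dien-1-one (colupulone ethyl enol ether) | CCOC1=C(C(=O)C(C)C)C(=O)C(CC=C(C)C)=C(O)C1(CC=C(C)C)CC=C(C)C | intermediate
18 | colupulone | CC(C)=CCC1=C(O)C(CC=C(C)C)(CC=C(C)C)C(=O)C(C(=O)C(C)C)=C1O | target

**Totals**

Total step count: 7. Longest linear sequence: 6 steps (steps 1, 2, 3, 4, 6, 7).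

**Steps most likely to fail, with fallbacks**

Step 6. The relay may break at several points:
- slow or O-selective acylation in the first stage;
- fragmentation of hindered enolate 14 by loss of the malonate (ketene formation), or its O-attack on the ynone;
- protonation of the allenolate before ring closure;
- ring-opening retro-Claisen cleavage by the released ethoxide instead of loss of the extra ester.

The fallback sets out from 13 and comes back at 18, using known reaction types one at a time with isolation after each. Compound 13 is prepared and purified on its own from 3 and 7 (NaH, THF). Its enolate (NaN(SiMe3)2, THF, −78 °C) is treated with 12 and quenched cold with AcOH, so that the conjugate adduct is isolated as the open-chain β-ethoxy enone diethyl 2-[3-ethoxy-6-methyl-2,2-bis(3-methylbut-2-en-1-yl)-5-oxohept-3-enoyl]-2-(3-methylbut-2-en-1-yl)propanedioate F1. Hydrolysis of this vinylogous ester (1 M HCl, THF) gives the triketo diester diethyl 2-[6-methyl-2,2-bis(3-methylbut-2-en-1-yl)-3,5-dioxoheptanoyl]-2-(3-methylbut-2-en-1-yl)propanedioate F2. NaOEt in EtOH at 23 °C then effects the Claisen (Dieckmann) cyclisation of the β-diketone carbon onto a malonate ester to give ethyl 4-hydroxy-1,5,5-tris(3-methylbut-2-en-1-yl)-3-(2-methylpropanoyl)-2,6-dioxocyclohex-3-ene-1-carboxylate F3, which should lose its ethoxycarbonyl group under the same conditions. Acidification gives 18 directly.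

Step 5. The released N,O-dimethylhydroxylamine may add to the ynone, or the ynol ether may be hydrated during the acidic quench. The fallback sets out from 8 and comes back at 12. Compound 8 is lithiated as before (n-BuLi, THF, −78 °C) and added to 2-methylpropanal to give 1-ethoxy-4-methylpent-1-yn-3-ol F4 (racemic). MnO2 in CH2Cl2 at 23 °C oxidises this propargylic alcohol to 12; no amine is set free and no acid is needed.

Step 3. The hindered diester may saponify incompletely, and a prenyl double bond may be captured by a carboxyl group (lactonisation) during acidification and decarboxylation of the diacid. The fallback sets out from 4 and comes back at 6. Krapcho de-ethoxycarbonylation (LiCl, H2O, DMSO, 160 °C) gives ethyl 5-methyl-2-(3-methylbut-2-en-1-yl)hex-4-enoate F5. Saponification (KOH, EtOH/H2O) and cold acidification give 6, so the malonic diacid and its decarboxylation are avoided.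

**Further compounds**

F1 | step 6 | diethyl 2-[3-ethoxy-6-methyl-2,2-bis(3-methylbut-2-en-1-yl)-5-oxohept-3-enoyl]-2-(3-methylbut-2-en-1-yl)propanedioate (alkene geometry not defined) | CCOC(=O)C(CC=C(C)C)(C(=O)OCC)C(=O)C(CC=C(C)C)(CC=C(C)C)C(OCC)=CC(=O)C(C)C
F2 | step 6 | diethyl 2-[6-methyl-2,2-bis(3-methylbut-2-en-1-yl)-3,5-dioxoheptanoyl]-2-(3-methylbut-2-en-1-yl)propanedioate | CCOC(=O)C(CC=C(C)C)(C(=O)OCC)C(=O)C(CC=C(C)C)(CC=C(C)C)C(=O)CC(=O)C(C)C
F3 | step 6 | ethyl 4-hydroxy-1,5,5-tris(3-methylbut-2-en-1-yl)-3-(2-methylpropanoyl)-2,6-dioxocyclohex-3-ene-1-carboxylate (racemic) | CCOC(=O)C1(CC=C(C)C)C(=O)C(C(=O)C(C)C)=C(O)C(CC=C(C)C)(CC=C(C)C)C1=O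
F4 | step 5 | 1-ethoxy-4-methylpent-1-yn-3-ol (racemic) | CCOC#CC(O)C(C)C
F5 | step 3 | ethyl 5-methyl-2-(3-methylbut-2-en-1-yl)hex-4-enoate | CCOC(=O)C(CC=C(C)C)CC=C(C)C
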